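A direct plan would build one resorcylate ring from acyclic carbonyl compounds and use it twice. A Michael–Dieckmann annulation would give cyclohexenone ester A1, dehydrogenation with bromine the methyl resorcylate A2, and ether and ester exchanges the upper acid A3 and the lower phenol A4. These would be joined by acylation through a mixed anhydride and freed by hydrogenolysis. Its weakest parts would be:
(a) the annulation and dehydrogenation, which would set two stereocentres without control only to erase them, and would expose an electron-rich resorcinol to bromine;
(b) the five alkylation and saponification operations between A2 and the two partners, which would add no skeletal bond and would pass through a hindered ester hydrolysis and a free resorcylic acid that loses CO2 easily;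
(c) the late acylation at the carbonyl of a 2,6-disubstituted benzoic acid, which would place the most hindered bond formation, and a choice between two phenols, on the most precious material.

**Plan of the new route**
- First cut: the aryl C–O bond para to the carboxyl group of the lower ring, giving acid 7 and boronic acid 14, whose boron is placed by C–H borylation.
- Second cut, in each ring: the neighbouring bonds ring–heptyl and ring–carbonyl, which lead back to an aryne.
- Enabling feature: in both benzene rings the carbon bearing the carbonyl group lies between the carbon bearing heptyl and the carbon bearing oxygen. An aryne across the first two, flanked by that oxygen as a methoxy group, takes up heptyl and the carbonyl electrophile in one operation and one orientation.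
- Neither ring is built: both are bought as fluoroarenes and dressed in the order heptyl plus carbonyl, boron, ester oxygen.
- Hence no cyclohexenone, stereocentre or dehydrogenation arises, no protecting group is put on in a step of its own, and the ester is closed at an unhindered aryl carbon instead of the hindered carbonyl.

Key step: step 2

Remark on the chemistry: the target has no stereocentre. n-Heptyllithium is assumed not to be a catalogue reagent and is prepared in step 1; 1-fluoro-3,5-dimethoxybenzene and 3-fluoroanisole are taken as commercial.

**Route**

Step 1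
Reactants: 1 1-bromoheptane
Product: 2 n-heptyllithium (ether solution, titrated)
Conditions: Li wire (2.2 equiv, about 1% Na), Et2O, −15 → −10 °C, Ar; filtered under Ar and titrated
Reagents that add atoms: lithium, [Li]
Why: Reductive lithiation of a primary alkyl bromide by lithium metal is the standard preparation of n-alkyllithiums, and the low temperature limits Wurtz coupling.

Step 2
Reactants: 3 1-fluoro-3,5-dimethoxybenzene; 2 n-heptyllithium
Product: 7 2-heptyl-4,6-dimethoxybenzoic acid, via (2-fluoro-4,6-dimethoxyphenyl)lithium 4 (not isolated), via 3,5-dimethoxybenzyne 5 (not isolated), via (2-heptyl-4,6-dimethoxyphenyl)lithium 6 (not isolated)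
Conditions: 3 added slowly to 2 (2.4 equiv), Et2O, rt → gentle reflux; then −78 °C, dry CO2 (excess) → rt; 2 M HCl, 0 °C
Reagents that add atoms: carbon dioxide, O=C=O
Why: Heptyllithium 2 should first remove the proton of 3 that lies between fluorine and a methoxy group, the most acidic one, and lithium species 4 then loses LiF to give aryne 5. A second equivalent of 2 adds to the aryne carbon remote from the flanking methoxy group, because the carbanion then forms on the carbon beside that oxygen, where induction and O–Li coordination stabilise it, and because the remote carbon is the more linear, more electrophilic end of the distorted triple bond; aryllithium 6 is then carboxylated by CO2 at exactly that carbon. The closest known reaction type is the carbolithiation of 3-alkoxyarynes generated from fluoroanisoles by alkyllithiums, followed by carboxylation, a classical entry to ethers of 6-alkylsalicylic acids. No ring is closed and no stereocentre is formed. The step needs three selectivities: the site of elimination, which the symmetry of 3 secures because both positions beside fluorine are equivalent; the sense of addition, which the methoxy group beside the triple bond secures; and alkyl over aryl addition to 5, which the excess of the more nucleophilic 2 and the slow inverse addition of 3 secure. The second methoxy group, meta to the carbon attacked, does not oppose this polarisation.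

Step 3
Reactants: 8 3-fluoroanisole; 2 n-heptyllithium
Product: 12 tert-butyl 2-heptyl-6-methoxybenzoate, via (2-fluoro-6-methoxyphenyl)lithium 9 (not isolated), via 3-methoxybenzyne 10 (not isolated), via (2-heptyl-6-methoxyphenyl)lithium 11 (not isolated)
Conditions: 8 added slowly to 2 (2.4 equiv), Et2O, rt → gentle reflux; then cannulated into Boc2O (3 equiv), THF, −78 °C → rt; H2O
Reagents that add atoms: di-tert-butyl dicarbonate, CC(C)(C)OC(=O)OC(=O)OC(C)(C)C
Why: The same aryne carbolithiation, here with a single C–H between fluorine and methoxy; aryllithium 11 is acylated by the dicarbonate to give the tert-butyl ester directly, and its two ortho substituents block a second addition to the ester.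

Step 4
Reactants: 12 tert-butyl 2-heptyl-6-methoxybenzoate
Product: 14 [4-(tert-butoxycarbonyl)-3-heptyl-5-methoxyphenyl]boronic acid, via tert-butyl 2-heptyl-6-methoxy-4-(4,4,5,5-tetramethyl-1,3,2-dioxaborolan-2-yl)benzoate 13 (not isolated)
Conditions: [Ir(OMe)(cod)]2 (1.5 mol %), 4,4'-di-tert-butyl-2,2'-bipyridine (3 mol %), B2pin2 (0.75 equiv), THF, 80 °C, Ar; then NaIO4 (3 equiv), NH4OAc (3 equiv), acetone/H2O, rt
Reagents that add atoms: bis(pinacolato)diboron, CC1(C)OB(OC1(C)C)B1OC(C)(C)C(C)(C)O1; water, O
Why: Iridium-catalysed aromatic C–H borylation is governed by steric hindrance: of the three ring hydrogens of 12 only H-4 has no ortho substituent (H-3 lies beside the heptyl chain, H-5 beside the methoxy group), and the ester cannot direct because both its ortho positions are occupied; periodate cleavage of the pinacol then frees the boronic acid.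

Step 5
Reactants: 7 2-heptyl-4,6-dimethoxybenzoic acid; 14 [4-(tert-butoxycarbonyl)-3-heptyl-5-methoxyphenyl]boronic acid
Product: 15 tert-butyl 2-heptyl-4-[(2-heptyl-4,6-dimethoxybenzoyl)oxy]-6-methoxybenzoate
Conditions: 7 (1.0 equiv), 14 (1.5 equiv), Cu(OTf)2 (0.4 equiv), urea (1.0 equiv), EtOAc, 60 °C, open to air
Reagents that add atoms: none
Why: Chan–Lam oxidative coupling of a carboxylic acid with an arylboronic acid: the unhindered aryl group of 14 is transferred to the divalent copper carboxylate of 7, air oxidises the complex to trivalent copper and C–O reductive elimination forms the aryl ester; the new bond is made at a ring carbon without ortho substituents, so the two ortho groups of 7 never face a nucleophile at the carbonyl.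

Step 6
Reactants: 15 tert-butyl 2-heptyl-4-[(2-heptyl-4,6-dimethoxybenzoyl)oxy]-6-methoxybenzoate
Product: 16 2-heptyl-4-[(2-heptyl-6-hydroxy-4-methoxybenzoyl)oxy]-6-hydroxybenzoic acid (CNP0234711.0)
Conditions: BCl3 (1 M in CH2Cl2, 5 equiv), CH2Cl2, −78 → 0 °C; poured onto ice/1 M HCl; concentration below 30 °C
Reagents that add atoms: none
Why: Chelation-controlled ether cleavage: BCl3 bound to each carbonyl oxygen delivers chloride to the methyl group of the methoxy group ortho to it through a six-membered chelate, while the para methoxy group, which cannot chelate, should stay at this temperature; the same Lewis acid ionises the tert-butyl ester, the aryl ester is not a substrate, and the cold work-up spares the salicylic acid from decarboxylation.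

**Compound list**

1 | 1-bromoheptane | CCCCCCCBr | starting material
2 | n-heptyllithium | [Li]CCCCCCC | intermediate
3 | 1-fluoro-3,5-dimethoxybenzene | COc1cc(F)cc(OC)c1 | starting material
4 | (2-fluoro-4,6-dimethoxyphenyl)lithium (not isolated) | [Li]c1c(F)cc(OC)cc1OC | intermediate
5 | 3,5-dimethoxybenzyne (not isolated) | COC1=CC(OC)=CC#C1 | intermediate
6 | (2-heptyl-4,6-dimethoxyphenyl)lithium (not isolated) | [Li]c1c(CCCCCCC)cc(OC)cc1OC | intermediate
7 | 2-heptyl-4,6-dimethoxybenzoic acid | CCCCCCCc1cc(OC)cc(OC)c1C(=O)O | intermediate
8 | 3-fluoroanisole | COc1cccc(F)c1 | starting material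
9 | (2-fluoro-6-methoxyphenyl)lithium (not isolated) | [Li]c1c(F)cccc1OC | intermediate
10 | 3-methoxybenzyne (not isolated) | COC1=CC=CC#C1 | intermediate
11 | (2-heptyl-6-methoxyphenyl)lithium (not isolated) | [Li]c1c(CCCCCCC)cccc1OC | intermediate
12 | tert-butyl 2-heptyl-6-methoxybenzoate | CCCCCCCc1cccc(OC)c1C(=O)OC(C)(C)C | intermediate
13 | tert-butyl 2-heptyl-6-methoxy-4-(4,4,5,5-tetramethyl-1,3,2-dioxaborolan-2-yl)benzoate (not isolated) | CCCCCCCc1cc(B2OC(C)(C)C(C)(C)O2)cc(OC)c1C(=O)OC(C)(C)C | intermediate
14 | [4-(tert-butoxycarbonyl)-3-heptyl-5-methoxyphenyl]boronic acid | CCCCCCCc1cc(B(O)O)cc(OC)c1C(=O)OC(C)(C)C | intermediate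
15 | tert-butyl 2-heptyl-4-[(2-heptyl-4,6-dimethoxybenzoyl)oxy]-6-methoxybenzoate | CCCCCCCc1cc(OC(=O)c2c(OC)cc(OC)cc2CCCCCCC)cc(OC)c1C(=O)OC(C)(C)C | intermediate
16 | 2-heptyl-4-[(2-heptyl-6-hydroxy-4-methoxybenzoyl)oxy]-6-hydroxybenzoic acid | CCCCCCCc1cc(OC(=O)c2c(O)cc(OC)cc2CCCCCCC)cc(O)c1C(=O)O | target

**Count and risks**

Total step count: 6. Longest linear sequence: 5 steps (steps 1, 3, 4, 5, 6).

Steps most likely to fail:

1. Step 5. The transfer of the aryl group to copper or the C–O reductive elimination could be slow with the bulky, electron-rich carboxylate, so that protodeboronation, oxidation to the phenol or homocoupling of 14 would outrun the coupling. The Lewis-acidic copper salt could also loosen the tert-butyl ester. The fallback would set out from 14 and 7 and come back at 15. Boronic acid 14 would be oxidised with 30% H2O2 and NaHCO3 in THF/H2O at 0 °C to tert-butyl 2-heptyl-4-hydroxy-6-methoxybenzoate F1. Acid 7 would be converted with (COCl)2 and a drop of DMF in CH2Cl2 into 2-heptyl-4,6-dimethoxybenzoyl chloride F2. F1 would then be acylated by F2 with Et3N and DMAP in CH2Cl2 to give 15. This returns to acyl substitution at the hindered carbonyl and is therefore held in reserve only.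

2. Step 2. Metalation of 3 could take place between the two methoxy groups, giving an anion that cannot eliminate, or aryllithium 4 or 6 could add to aryne 5 in place of 2 and give biaryls. The fallback would set out from 1 and come back at 7. Bromide 1 would be turned with Mg in Et2O into heptylmagnesium bromide F3, which would be coupled with commercial 1-bromo-3,5-dimethoxybenzene F4 under NiCl2(dppp) catalysis (dppp = 1,3-bis(diphenylphosphino)propane; Kumada coupling) to 1-heptyl-3,5-dimethoxybenzene F5. Vilsmeier–Haack formylation (POCl3, DMF), directed by the two methoxy groups to the position beside the chain, would give 2-heptyl-4,6-dimethoxybenzaldehyde F6. Pinnick oxidation (NaClO2, NaH2PO4, 2-methyl-2-butene, t-BuOH/H2O) would give 7.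

3. Step 6. The excess of Lewis acid needed for three cleavages could erode the para methyl ether or the aryl ester, or the lower methyl ether could resist once its neighbour has become a boron carboxylate. The fallback would set out from 2 and come back at 16; it would carry the two ortho oxygens as methoxymethyl ethers, which leave with the tert-butyl ester under a Brønsted acid that cannot touch a methyl ether.
   - Commercial 3-fluoro-5-methoxyphenol F7 would be converted with MOMCl and i-Pr2NEt in CH2Cl2 into 1-fluoro-3-methoxy-5-(methoxymethoxy)benzene F8, and commercial 3-fluorophenol F9 likewise into 1-fluoro-3-(methoxymethoxy)benzene F10.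
   - With 2 under the conditions of step 2 (metalation now between fluorine and the more strongly coordinating acetal oxygen, CO2 quench, work-up at pH 4) F8 would give 2-heptyl-4-methoxy-6-(methoxymethoxy)benzoic acid F11. Under the conditions of step 3 F10 would give tert-butyl 2-heptyl-6-(methoxymethoxy)benzoate F12.
   - Borylation and periodate cleavage as in step 4 would turn F12 into [4-(tert-butoxycarbonyl)-3-heptyl-5-(methoxymethoxy)phenyl]boronic acid F13.
   - The coupling of step 5 with F11 would give tert-butyl 2-heptyl-4-{[2-heptyl-4-methoxy-6-(methoxymethoxy)benzoyl]oxy}-6-(methoxymethoxy)benzoate F14.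
   - CF3CO2H in wet CH2Cl2 at 0 °C would remove both acetals and the tert-butyl ester to give 16.

**Further compounds**

F1 | step 5 | tert-butyl 2-heptyl-4-hydroxy-6-methoxybenzoate | CCCCCCCc1cc(O)cc(OC)c1C(=O)OC(C)(C)C
F2 | step 5 | 2-heptyl-4,6-dimethoxybenzoyl chloride | CCCCCCCc1cc(OC)cc(OC)c1C(Cl)=O
F3 | step 2 | heptylmagnesium bromide | CCCCCCC[Mg]Br
F4 | step 2 | 1-bromo-3,5-dimethoxybenzene | COc1cc(Br)cc(OC)c1
F5 | step 2 | 1-heptyl-3,5-dimethoxybenzene | CCCCCCCc1cc(OC)cc(OC)c1
F6 | step 2 | 2-heptyl-4,6-dimethoxybenzaldehyde | CCCCCCCc1cc(OC)cc(OC)c1C=O
F7 | step 6 | 3-fluoro-5-methoxyphenol | COc1cc(O)cc(F)c1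
F8 | step 6 | 1-fluoro-3-methoxy-5-(methoxymethoxy)benzene | COCOc1cc(F)cc(OC)c1
F9 | step 6 | 3-fluorophenol | Oc1cccc(F)c1
F10 | step 6 | 1-fluoro-3-(methoxymethoxy)benzene | COCOc1cccc(F)c1
F11 | step 6 | 2-heptyl-4-methoxy-6-(methoxymethoxy)benzoic acid | CCCCCCCc1cc(OC)cc(OCOC)c1C(=O)O
F12 | step 6 | tert-butyl 2-heptyl-6-(methoxymethoxy)benzoate | CCCCCCCc1cccc(OCOC)c1C(=O)OC(C)(C)C
F13 | step 6 | [4-(tert-butoxycarbonyl)-3-heptyl-5-(methoxymethoxy)phenyl]boronic acid | CCCCCCCc1cc(B(O)O)cc(OCOC)c1C(=O)OC(C)(C)C
F14 | step 6 | tert-butyl 2-heptyl-4-{[2-heptyl-4-methoxy-6-(methoxymethoxy)benzoyl]oxy}-6-(methoxymethoxy)benzoate | CCCCCCCc1cc(OC(=O)c2c(OCOC)cc(OC)cc2CCCCCCC)cc(OCOC)c1C(=O)OC(C)(C)C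
A1 | direct plan | methyl 6-heptyl-2-hydroxy-4-oxocyclohex-2-ene-1-carboxylate (racemic) | CCCCCCCC1CC(=O)C=C(O)C1C(=O)OC
A2 | direct plan | methyl 6-heptyl-2,4-dihydroxybenzoate | CCCCCCCc1cc(O)cc(O)c1C(=O)OC
A3 | direct plan | 2-(benzyloxy)-6-heptyl-4-methoxybenzoic acid | CCCCCCCc1cc(OC)cc(OCc2ccccc2)c1C(=O)O
A4 | direct plan | benzyl 6-heptyl-2,4-dihydroxybenzoate | CCCCCCCc1cc(O)cc(O)c1C(=O)OCc1ccccc1
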